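**Retrosynthetic overview**

1. Target ⇐ acylation of the free C8–OH of a 4,7-oxa-bridged methyl ketal with (E)-N-methylurocanic acid, then one acid step that frees the CH2OH and the hemiketal.
2. Dihydrofuran and C7 ⇐ bridged hydroxypyranone (MeLi on the C7 ketone, then pyranose→furanose transposition) ⇐ oxidative rearrangement of a furylcarbinol held in a furanophane.
3. Ten-membered ring ⇐ intramolecular Nozaki–Hiyama–Kishi closure of C7–C8 (bromofuran + aldehyde); C2=C3 with its furan ⇐ Z-bromo-Wittig/Suzuki on the C2 aldehyde.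
4. Cyclohexene with differentiated C2 ester and C8 acetal ⇐ formylation and retro-Claisen opening of a cis-fused cyclobutanone ⇐ [2+2] cycloaddition of dichloroketene to (R)-α-phellandrene (C14 sets C1 and C10).
5. Ring order: bought cyclohexadiene → cyclobutanone ([2+2], later opened) → furan (bought) → ten-membered carbocycle → pyranone → dihydrofuran.

Assumption: (R)-(−)-α-phellandrene and (E)-3-(1-methyl-1H-imidazol-4-yl)prop-2-enoic acid are bought. Macrocycle names use eunicellane numbering (ring C1–C10; cyclohexene C1, C10–C14; C15 on C3; C16 = methyl on C7); all macrocycles are 1S,10R,14R.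

**Route**

Step 1
Reactants: 1 (R)-(−)-α-phellandrene; 2 trichloroacetyl chloride
Product: 4 (1R,5R,6R)-8,8-dichloro-2-methyl-5-(propan-2-yl)bicyclo[4.2.0]oct-2-en-7-one (cis-fused; four-membered ring anti to the isopropyl group), via dichloroketene 3 (not isolated)
Conditions: Zn–Cu, Et2O, sonication, 15–20 °C, slow addition of 2
Reagents that add atoms: trichloroacetyl chloride (2) ClC(=O)C(Cl)(Cl)Cl
Why: Thermal ketene–alkene [2+2] cycloaddition in which the ketene carbonyl carbon bonds to the diene terminus next to the CH(iPr) carbon and CCl2 to the allylic carbon, suprafacially on the cis-disubstituted double bond and anti to the isopropyl group, so the bought stereocentre sets both ring-fusion centres.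

Step 2
Reactants: 4 the dichlorocyclobutanone
Product: 5 (1R,5R,6R)-2-methyl-5-(propan-2-yl)bicyclo[4.2.0]oct-2-en-7-one
Conditions: Zn dust, AcOH, rt → 50 °C
Reagents that add atoms: none
Why: Zinc reduction of the α,α-dichloroketone (via zinc enolates) removes both chlorines without touching the cis ring fusion or the alkene.

Step 3
Reactants: 5 the cyclobutanone; 6 tert-butoxybis(dimethylamino)methane (Bredereck's reagent)
Product: 7 (E)-8-[(dimethylamino)methylidene]-2-methyl-5-(propan-2-yl)bicyclo[4.2.0]oct-2-en-7-one (ring stereocentres as in 5)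
Conditions: neat 6, 60 °C
Reagents that add atoms: Bredereck's reagent (6) CC(C)(C)OC(N(C)C)N(C)C
Why: Aminomethylenation (a formylation equivalent) at the only α-CH2 of the cyclobutanone gives the vinylogous amide; the bridgehead α-carbon cannot condense.

Step 4
Reactants: 7 the enaminone
Product: 8 methyl (1R,2R,6R)-2-(2,2-dimethoxyethyl)-3-methyl-6-(propan-2-yl)cyclohex-3-ene-1-carboxylate
Conditions: p-TsOH·H2O (1.2 equiv), MeOH, reflux
Reagents that add atoms: methanol CO
Why: Acidic methanolysis gives the β-keto acetal, and strain-driven retro-Claisen cleavage of the cyclobutanone by methanol leaves the ester on C1 and the acetal-terminated two-carbon arm on C10 with both stereocentres untouched.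

Step 5
Reactants: 8 the ester acetal
Product: 9 (1R,2R,6R)-2-(2,2-dimethoxyethyl)-3-methyl-6-(propan-2-yl)cyclohex-3-ene-1-carbaldehyde
Conditions: DIBAL-H (1.1 equiv), CH2Cl2, −78 °C; Rochelle salt
Reagents that add atoms: none
Why: DIBAL-H partial reduction, in which the aluminium hemiacetal is stable at −78 °C and gives the aldehyde only on work-up; the acetal is inert and the low temperature avoids epimerisation at C1.

Step 6
Reactants: 9 the aldehyde; 10 methyl (triphenylphosphoranylidene)acetate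
Product: 12 methyl (Z)-2-bromo-3-[6-(2,2-dimethoxyethyl)-5-methyl-2-(propan-2-yl)cyclohex-4-en-1-yl]prop-2-enoate (ring stereocentres as in 9), via bromo ylide 11 (not isolated)
Conditions: 10 (1.6 equiv), NBS (1.5 equiv), CH2Cl2, −20 °C, 30 min; then 9, −20 °C → rt
Reagents that add atoms: methyl (triphenylphosphoranylidene)acetate (10) COC(=O)C=P(c1ccccc1)(c1ccccc1)c1ccccc1; N-bromosuccinimide BrN1C(=O)CCC1=O
Why: Wittig olefination with the stabilised α-bromo ylide (made in the flask by bromination of the ylide) places the ester trans to the ring, giving the (Z)-α-bromoenoate.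

Step 7
Reactants: 12 the (Z)-bromoenoate; 13 furan-2-ylboronic acid
Product: 14 methyl (E)-2-(furan-2-yl)-3-[6-(2,2-dimethoxyethyl)-5-methyl-2-(propan-2-yl)cyclohex-4-en-1-yl]prop-2-enoate
Conditions: 13 (2 equiv), Pd(PPh3)4 (5 mol %), K2CO3, DME/H2O, 70 °C
Reagents that add atoms: furan-2-ylboronic acid (13) OB(O)c1ccco1
Why: Suzuki–Miyaura cross-coupling of the electron-poor vinyl bromide proceeds with retention, so the furan ends up cis to C1 as the later C1–C2=C3–C4 ring geometry requires.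

Step 8
Reactants: 14 the furyl acrylate
Product: 15 methyl (E)-2-(5-bromofuran-2-yl)-3-[6-(2,2-dimethoxyethyl)-5-methyl-2-(propan-2-yl)cyclohex-4-en-1-yl]prop-2-enoate
Conditions: NBS (1.05 equiv), DMF, 0 °C, dark
Reagents that add atoms: N-bromosuccinimide BrN1C(=O)CCC1=O
Why: Electrophilic aromatic substitution, in which NBS in DMF brominates the free α-position of the 2-substituted furan faster than it attacks the trisubstituted alkene or the enoate.

Step 9
Reactants: 15 the bromofuryl acetal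
Product: 16 methyl (E)-2-(5-bromofuran-2-yl)-3-[5-methyl-6-(2-oxoethyl)-2-(propan-2-yl)cyclohex-4-en-1-yl]prop-2-enoate
Conditions: p-TsOH (cat.), acetone/H2O 10:1, rt
Reagents that add atoms: water O
Why: Acid-catalysed acetal hydrolysis unmasks the C8 aldehyde; ester, vinylfuran and bromide tolerate the mild acid.

Step 10
Reactants: 16 the bromofuryl aldehyde
Product: 17 methyl (2E,8S)-8-hydroxy-4,7-epoxy-16-noreunicella-2,4,6,11-tetraen-15-oate (furanophane: C4–C7 are the furan carbons; CO2Me on C3 trans to C1)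
Conditions: CrCl2 (10 equiv), NiCl2 (0.1 equiv), DMSO/THF, rt, 2 mM, syringe-pump addition
Reagents that add atoms: none
Why: Intramolecular Nozaki–Hiyama–Kishi reaction in which the furylchromium(III) species adds only to the aldehyde; ring closure under control of C1/C10 is expected to give one C8 epimer, taken here as 8S, although the sense of induction cannot be predicted with confidence.

Step 11
Reactants: 17 the furanophane hydroxy ester
Product: 18 (2Z,8S)-4,7-epoxy-16-noreunicella-2,4,6,11-tetraene-8,15-diol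
Conditions: DIBAL-H (3.5 equiv), CH2Cl2, −78 → −40 °C
Reagents that add atoms: none
Why: DIBAL-H 1,2-reduction of the conjugated methyl ester gives the primary allylic alcohol; the furan, the alkenes and the C8 alkoxide are inert.

Step 12
Reactants: 18 the diol
Product: 19 (2Z,8S)-15-[(triisopropylsilyl)oxy]-4,7-epoxy-16-noreunicella-2,4,6,11-tetraen-8-ol
Conditions: TIPSCl (1.1 equiv), imidazole, DMF, 0 °C
Reagents that add atoms: triisopropylsilyl chloride CC(C)[Si](Cl)(C(C)C)C(C)C
Why: Silylation with the bulky TIPSCl is selective for the primary allylic hydroxyl over the hindered secondary furylcarbinol.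

Step 13
Reactants: 19 the furylcarbinol
Product: 20 (2Z,4S,8S)-4-hydroxy-15-[(triisopropylsilyl)oxy]-4,8-epoxy-16-noreunicella-2,5,11-trien-7-one (bridged 6-hydroxy-2H-pyran-3(6H)-one; C3 and C9 cis on the pyranone)
Conditions: VO(acac)2 (5 mol %), t-BuOOH, CH2Cl2, 0 °C → rt
Reagents that add atoms: tert-butyl hydroperoxide CC(C)(C)OO
Why: Hydroxyl-directed vanadium-catalysed Achmatowicz rearrangement oxidises only the furan next to the C8 carbinol, and O8 traps the cis-enedione as the bridged hydroxypyranone, whose C4 configuration is fixed by the bridge; the remote alkenes are untouched.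

Step 14
Reactants: 20 the hydroxypyranone
Product: 21 (2Z,4S,7S,8S)-15-[(triisopropylsilyl)oxy]-4,8-epoxyeunicella-2,5,11-triene-4,7-diol (C16 methyl trans to C9)
Conditions: MeLi (3.5 equiv), THF, −78 °C; aq. NH4Cl
Reagents that add atoms: methyllithium [Li]C
Why: 1,2-Addition of methyllithium to the enone carbonyl (the hemiketal is masked as its lithium alkoxide) from the face opposite the five-atom bridge sets C7 as 7S.

Step 15
Reactants: 21 the pyranose diol
Product: 22 (2Z,4R,7S,8S)-4-methoxy-15-[(triisopropylsilyl)oxy]-4,7-epoxyeunicella-2,5,11-trien-8-ol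
Conditions: PPTS (0.2 equiv), MeOH, rt
Reagents that add atoms: methanol CO
Why: Acid-catalysed ring–chain tautomerism and ketalisation under thermodynamic control (pyranose→furanose transposition) let the tertiary O7 close the 2,5-dihydrofuran on C4, with C4 fixed as 4R by the bridge, and free the C8 hydroxyl.

Step 16
Reactants: 22 the furanose methyl ketal; 23 (E)-3-(1-methyl-1H-imidazol-4-yl)prop-2-enoic acid
Product: 24 (2Z,4R,7S,8S)-4-methoxy-15-[(triisopropylsilyl)oxy]-4,7-epoxyeunicella-2,5,11-trien-8-yl (E)-3-(1-methyl-1H-imidazol-4-yl)prop-2-enoate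
Conditions: 23, DCC, DMAP, CH2Cl2/DMF, rt → 40 °C
Reagents that add atoms: (E)-3-(1-methyl-1H-imidazol-4-yl)prop-2-enoic acid (23) OC(=O)/C=C/c1cn(C)cn1
Why: Steglich esterification (DCC/DMAP) of the only free hydroxyl, the secondary C8–OH, with the E-configured acid; no stereocentre is touched.

Step 17
Reactants: 24 the protected ester
Product: 25 (2Z,4R,7S,8S)-4,15-dihydroxy-4,7-epoxyeunicella-2,5,11-trien-8-yl (E)-3-(1-methyl-1H-imidazol-4-yl)prop-2-enoate (target CNP0196085.1)
Conditions: 48% aq. HF, MeCN, 0 °C → rt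
Reagents that add atoms: water O
Why: Aqueous HF cleaves the Si–O bond and hydrolyses the bis-allylic methyl ketal through its oxocarbenium ion to the hemiketal, whose configuration is dictated by the oxa-bridge (C7 carries no hydrogen, so no furan can form).

**Compound list**

1 | (R)-(−)-α-phellandrene, (5R)-2-methyl-5-(propan-2-yl)cyclohexa-1,3-diene | CC1=CC[C@H](C(C)C)C=C1 | starting material
2 | trichloroacetyl chloride | ClC(=O)C(Cl)(Cl)Cl | starting material
3 | dichloroketene | ClC(Cl)=C=O | intermediate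
4 | (1R,5R,6R)-8,8-dichloro-2-methyl-5-(propan-2-yl)bicyclo[4.2.0]oct-2-en-7-one | CC1=CC[C@H](C(C)C)[C@H]2C(=O)C(Cl)(Cl)[C@@H]12 | intermediate
5 | (1R,5R,6R)-2-methyl-5-(propan-2-yl)bicyclo[4.2.0]oct-2-en-7-one | CC1=CC[C@H](C(C)C)[C@H]2C(=O)C[C@@H]12 | intermediate
6 | tert-butoxybis(dimethylamino)methane (Bredereck's reagent) | CC(C)(C)OC(N(C)C)N(C)C | starting material
7 | (E)-8-[(dimethylamino)methylidene]-2-methyl-5-(propan-2-yl)bicyclo[4.2.0]oct-2-en-7-one | CC1=CC[C@H](C(C)C)[C@H]2C(=O)/C(=C/N(C)C)[C@@H]12 | intermediate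
8 | methyl (1R,2R,6R)-2-(2,2-dimethoxyethyl)-3-methyl-6-(propan-2-yl)cyclohex-3-ene-1-carboxylate | CC1=CC[C@H](C(C)C)[C@@H](C(=O)OC)[C@H]1CC(OC)OC | intermediate
9 | (1R,2R,6R)-2-(2,2-dimethoxyethyl)-3-methyl-6-(propan-2-yl)cyclohex-3-ene-1-carbaldehyde | CC1=CC[C@H](C(C)C)[C@@H](C=O)[C@H]1CC(OC)OC | intermediate
10 | methyl (triphenylphosphoranylidene)acetate | COC(=O)C=P(c1ccccc1)(c1ccccc1)c1ccccc1 | starting material
11 | methyl bromo(triphenylphosphoranylidene)acetate (bromo ylide) | COC(=O)C(Br)=P(c1ccccc1)(c1ccccc1)c1ccccc1 | intermediate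
12 | methyl (Z)-2-bromo-3-[6-(2,2-dimethoxyethyl)-5-methyl-2-(propan-2-yl)cyclohex-4-en-1-yl]prop-2-enoate | CC1=CC[C@H](C(C)C)[C@@H](/C=C(\Br)C(=O)OC)[C@H]1CC(OC)OC | intermediate
13 | furan-2-ylboronic acid | OB(O)c1ccco1 | starting material
14 | methyl (E)-2-(furan-2-yl)-3-[6-(2,2-dimethoxyethyl)-5-methyl-2-(propan-2-yl)cyclohex-4-en-1-yl]prop-2-enoate | CC1=CC[C@H](C(C)C)[C@@H](/C=C(\c2ccco2)C(=O)OC)[C@H]1CC(OC)OC | intermediate
15 | methyl (E)-2-(5-bromofuran-2-yl)-3-[6-(2,2-dimethoxyethyl)-5-methyl-2-(propan-2-yl)cyclohex-4-en-1-yl]prop-2-enoate | CC1=CC[C@H](C(C)C)[C@@H](/C=C(\c2ccc(Br)o2)C(=O)OC)[C@H]1CC(OC)OC | intermediate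
16 | methyl (E)-2-(5-bromofuran-2-yl)-3-[5-methyl-6-(2-oxoethyl)-2-(propan-2-yl)cyclohex-4-en-1-yl]prop-2-enoate | CC1=CC[C@H](C(C)C)[C@@H](/C=C(\c2ccc(Br)o2)C(=O)OC)[C@H]1CC=O | intermediate
17 | methyl (2E,8S)-8-hydroxy-4,7-epoxy-16-noreunicella-2,4,6,11-tetraen-15-oate (furanophane) | CC1=CC[C@H](C(C)C)[C@H]2/C=C(/C(=O)OC)c3ccc(o3)[C@@H](O)C[C@@H]12 | intermediate
18 | (2Z,8S)-4,7-epoxy-16-noreunicella-2,4,6,11-tetraene-8,15-diol | CC1=CC[C@H](C(C)C)[C@H]2/C=C(/CO)c3ccc(o3)[C@@H](O)C[C@@H]12 | intermediate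
19 | (2Z,8S)-15-[(triisopropylsilyl)oxy]-4,7-epoxy-16-noreunicella-2,4,6,11-tetraen-8-ol | CC1=CC[C@H](C(C)C)[C@H]2/C=C(/CO[Si](C(C)C)(C(C)C)C(C)C)c3ccc(o3)[C@@H](O)C[C@@H]12 | intermediate
20 | (2Z,4S,8S)-4-hydroxy-15-[(triisopropylsilyl)oxy]-4,8-epoxy-16-noreunicella-2,5,11-trien-7-one | CC1=CC[C@H](C(C)C)[C@H]2/C=C(/CO[Si](C(C)C)(C(C)C)C(C)C)[C@]3(O)C=CC(=O)[C@@H](O3)C[C@@H]12 | intermediate
21 | (2Z,4S,7S,8S)-15-[(triisopropylsilyl)oxy]-4,8-epoxyeunicella-2,5,11-triene-4,7-diol | CC1=CC[C@H](C(C)C)[C@H]2/C=C(/CO[Si](C(C)C)(C(C)C)C(C)C)[C@]3(O)C=C[C@](C)(O)[C@@H](O3)C[C@@H]12 | intermediate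
22 | (2Z,4R,7S,8S)-4-methoxy-15-[(triisopropylsilyl)oxy]-4,7-epoxyeunicella-2,5,11-trien-8-ol | CC1=CC[C@H](C(C)C)[C@H]2/C=C(/CO[Si](C(C)C)(C(C)C)C(C)C)[C@@]3(OC)C=C[C@](C)(O3)[C@@H](O)C[C@@H]12 | intermediate
23 | (E)-3-(1-methyl-1H-imidazol-4-yl)prop-2-enoic acid | OC(=O)/C=C/c1cn(C)cn1 | starting material
24 | (2Z,4R,7S,8S)-4-methoxy-15-[(triisopropylsilyl)oxy]-4,7-epoxyeunicella-2,5,11-trien-8-yl (E)-3-(1-methyl-1H-imidazol-4-yl)prop-2-enoate | CC1=CC[C@H](C(C)C)[C@H]2/C=C(/CO[Si](C(C)C)(C(C)C)C(C)C)[C@@]3(OC)C=C[C@](C)(O3)[C@@H](OC(=O)/C=C/c3cn(C)cn3)C[C@@H]12 | intermediate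
25 | (2Z,4R,7S,8S)-4,15-dihydroxy-4,7-epoxyeunicella-2,5,11-trien-8-yl (E)-3-(1-methyl-1H-imidazol-4-yl)prop-2-enoate | CC1=CC[C@H](C(C)C)[C@H]2/C=C(/CO)[C@@]3(O)C=C[C@](C)(O3)[C@@H](OC(=O)/C=C/c3cn(C)cn3)C[C@@H]12 | target

**Totals and risks**

Total step count: 17. Longest linear sequence: 17 (1 → 25).

Three steps most likely to fail:

1. Step 10 (strain of the furanophane, and the sense of induction at C8 is not secured). Fallback: form the C8 carbinol before ring closure and close the ring at C3–C4 by Stille coupling. Setting out from 12, acetal hydrolysis (TsOH, acetone/H2O) gives bromoenoate aldehyde F1. 2,5-Bis(tributylstannyl)furan and n-BuLi (THF, −78 °C) give 5-(tributylstannyl)furan-2-yllithium F2, which adds only to the aldehyde of F1. After chromatographic separation of the C8 epimers this gives (8S)-stannylfuryl carbinol F3. Pd2(dba)3/AsPh3/CuI in DMF at high dilution then couples the furylstannane with the vinyl bromide with retention and comes back to the route at 17.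

2. Step 14 (MeLi may enolise at C8 or open the free hemiketal to the enedione). Fallback: mask the hemiketal before the addition. Setting out from 20, brief treatment with MeOH/PPTS caps the anomeric hydroxyl and gives methyl pyranoside ketone F4. MeLi/CeCl3 (THF, −78 °C) adds to this base-stable ketone from the face opposite the bridge and gives tertiary alcohol F5. Prolonged PPTS/MeOH moves the ketal from O8 to O7 and comes back to the route at 22.

3. Step 17 (one acid step must both desilylate and hydrolyse the ketal without harming the allylic hemiketal). Fallback: stage the two events with orthogonal reagents. Setting out from 24, TBAF buffered with AcOH (THF, 0 °C) removes only the silyl ether and gives primary alcohol methyl ketal F6. CSA in MeCN/H2O (rt) then exchanges OMe for OH and comes back to the route at 25.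

**Further compounds**

F1 | step 10 | methyl (Z)-2-bromo-3-[5-methyl-6-(2-oxoethyl)-2-(propan-2-yl)cyclohex-4-en-1-yl]prop-2-enoate | CC1=CC[C@H](C(C)C)[C@@H](/C=C(\Br)C(=O)OC)[C@H]1CC=O
F2 | step 10 | 5-(tributylstannyl)furan-2-yllithium | [Li]c1ccc([Sn](CCCC)(CCCC)CCCC)o1
F3 | step 10 | methyl (Z)-2-bromo-3-{6-[(2S)-2-hydroxy-2-(5-tributylstannylfuran-2-yl)ethyl]-5-methyl-2-(propan-2-yl)cyclohex-4-en-1-yl}prop-2-enoate (8S carbinol) | CC1=CC[C@H](C(C)C)[C@@H](/C=C(\Br)C(=O)OC)[C@H]1C[C@H](O)c1ccc([Sn](CCCC)(CCCC)CCCC)o1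
F4 | step 14 | (2Z,4S,8S)-4-methoxy-15-[(triisopropylsilyl)oxy]-4,8-epoxy-16-noreunicella-2,5,11-trien-7-one | CC1=CC[C@H](C(C)C)[C@H]2/C=C(/CO[Si](C(C)C)(C(C)C)C(C)C)[C@]3(OC)C=CC(=O)[C@@H](O3)C[C@@H]12
F5 | step 14 | (2Z,4S,7S,8S)-4-methoxy-15-[(triisopropylsilyl)oxy]-4,8-epoxyeunicella-2,5,11-trien-7-ol | CC1=CC[C@H](C(C)C)[C@H]2/C=C(/CO[Si](C(C)C)(C(C)C)C(C)C)[C@]3(OC)C=C[C@](C)(O)[C@@H](O3)C[C@@H]12
F6 | step 17 | (2Z,4R,7S,8S)-15-hydroxy-4-methoxy-4,7-epoxyeunicella-2,5,11-trien-8-yl (E)-3-(1-methyl-1H-imidazol-4-yl)prop-2-enoate | CC1=CC[C@H](C(C)C)[C@H]2/C=C(/CO)[C@@]3(OC)C=C[C@](C)(O3)[C@@H](OC(=O)/C=C/c3cn(C)cn3)C[C@@H]12
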